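**Retrosynthetic overview**

1. Feature: ring A carries oxygen on C5, C7 and C8a, that is on alternate carbons as in a folded polyketide, and C7, C6 and the 3-hydroxy-3-methylbutyl chain on C6 are together the seven carbons and the ring oxygen of 6,6-dimethyltetrahydropyran-2-one opened at its acyl–oxygen bond.
2. Last disconnection: the two benzyl ethers on ring B, removed by hydrogenolysis.
3. Key disconnection: C7–C8 and C5–C6 of ring A. The lithiated 2-methyl group of a 6-aryl-2-methyl-4-pyranone-3-carboxylate is acylated by the lactone, and the keto ester then closes onto the ester by Claisen condensation.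
4. Pyranone (ring C): C-acylation of methyl acetoacetate by an arylpropioloyl chloride and 6-endo-dig O-cyclisation. The acid comes from 2,4-bis(benzyloxy)benzaldehyde by Corey–Fuchs homologation and carboxylation, the lactone from methyl 5-oxohexanoate and MeMgBr.
5. Ring order: ring B is bought, ring C is closed in step 4, ring A in step 6.

Key step: step 6

Remark on the chemistry: the target has no stereocentre, so nothing has to be set or preserved; fallback compounds that carry a transient stereocentre are racemic.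

**Route**

Step 1
Reactants: 1 2,4-bis(benzyloxy)benzaldehyde
Product: 2 2,4-bis(benzyloxy)-1-(2,2-dibromoethenyl)benzene
Conditions: CBr4 (2 equiv), PPh3 (4 equiv), CH2Cl2, 0 °C
Reagents that add atoms: carbon tetrabromide, BrC(Br)(Br)Br
Why: Corey–Fuchs dibromo-olefination, in which the ylide Ph3P=CBr2 formed from CBr4 and PPh3 undergoes a Wittig reaction with the aryl aldehyde under neutral conditions that leave the benzyl ethers alone.

Step 2
Reactants: 2 2,4-bis(benzyloxy)-1-(2,2-dibromoethenyl)benzene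
Product: 4 3-[2,4-bis(benzyloxy)phenyl]prop-2-ynoic acid, via lithium arylacetylide 3 (not isolated)
Conditions: n-BuLi (2.2 equiv), THF, −78 °C; CO2, −78 °C to rt; aq. HCl
Reagents that add atoms: carbon dioxide, O=C=O
Why: Second stage of the Corey–Fuchs sequence (Br/Li exchange, Fritsch–Buttenberg–Wiechert shift, deprotonation to the acetylide) followed by carboxylation of the acetylide, a standard route to arylpropiolic acids at a temperature where benzyl ethers are not metallated.

Step 3
Reactants: 4 3-[2,4-bis(benzyloxy)phenyl]prop-2-ynoic acid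
Product: 5 3-[2,4-bis(benzyloxy)phenyl]prop-2-ynoyl chloride
Conditions: (COCl)2, DMF (cat.), CH2Cl2, 0 °C to rt; evaporated and used crude
Reagents that add atoms: oxalyl chloride, O=C(Cl)C(Cl)=O
Why: Acid chloride formation through the Vilsmeier-type chloroiminium catalyst runs at or below room temperature, where the conjugated alkyne and the benzyl ethers should survive.

Step 4
Reactants: 5 3-[2,4-bis(benzyloxy)phenyl]prop-2-ynoyl chloride; 6 methyl acetoacetate
Product: 8 methyl 6-[2,4-bis(benzyloxy)phenyl]-2-methyl-4-oxo-4H-pyran-3-carboxylate, via triketo ester 7 (not isolated)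
Conditions: MgCl2, pyridine, CH2Cl2, 0 °C to rt; 1 M HCl wash; then TsOH·H2O (cat.), toluene, 60 °C
Reagents that add atoms: none
Why: C-acylation of the magnesium enolate of a β-keto ester by an acid chloride gives triacylmethane 7, whose acetyl enol oxygen adds to the ynone at the aryl-bearing carbon in a 6-endo-dig oxa-Michael cyclisation, the classical 4-pyranone synthesis from arylpropioloyl chlorides and acetoacetates.

Step 5
Reactants: 9 methyl 5-oxohexanoate
Product: 11 6,6-dimethyltetrahydro-2H-pyran-2-one, via hydroxy ester 10 (not isolated)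
Conditions: MeMgBr (1.05 equiv), THF, −78 to −20 °C; aq. NH4Cl; then TsOH·H2O (cat.), CH2Cl2, rt
Reagents that add atoms: methylmagnesium bromide, C[Mg]Br
Why: Chemoselective Grignard addition to the ketone of a δ-keto ester at low temperature, followed by acid-catalysed lactonisation of the tertiary hydroxy ester to the six-membered lactone.

Step 6
Reactants: 8 methyl 6-[2,4-bis(benzyloxy)phenyl]-2-methyl-4-oxo-4H-pyran-3-carboxylate; 11 6,6-dimethyltetrahydro-2H-pyran-2-one
Product: 13 2-[2,4-bis(benzyloxy)phenyl]-5,7-dihydroxy-6-(3-hydroxy-3-methylbutyl)-4H-chromen-4-one, via keto ester 12 (not isolated)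
Conditions: LiN(iPr)2 (1.05 equiv), THF, −78 °C; 11 (1.1 equiv), −78 to −20 °C; LiN(iPr)2 (3.2 equiv), −78 to 0 °C; aq. NH4Cl
Reagents that add atoms: none
Why: Proposed new method: one equivalent of LiN(iPr)2 removes a proton from the 2-methyl group of 8 (future C8), the only site whose anion is delocalised into both the ring ketone and the C3 ester, and this dienolate attacks the lactone carbonyl of 11 (future C7); collapse of the adduct frees the tertiary alkoxide, which takes up the now doubly activated C8–H, so that 12 is held as its enolate and neither reverts nor consumes a second molecule of the anion. The further LiN(iPr)2 then deprotonates the other α-carbon of the new ketone (future C6) to give a 1,3-dianion whose terminal carbanion adds to the neighbouring ester carbon (future C5) in a 6-exo-trig Claisen closure of ring A, and loss of methoxide with enolisation gives the aromatic 5,7-diol. The closest known reaction type is acylation of a laterally lithiated ortho-toluate by an ester or lactone followed by base-induced Claisen cyclisation to a 2-substituted naphthalene-1,3-diol, and lateral lithiation of 2-methyl-4-pyranones is itself established. No stereocentre is formed. The step needs C- over O-cyclisation (closure of the C7 enolate oxygen on the ester would give a pyranopyrandione), which is secured by converting the monoenolate fully into the dianion at −78 °C before warming so that C6 is the most nucleophilic site, while self-condensation of the lactone is avoided because no free amide base is present while 11 is consumed. The ortho relation of methyl and ester on the pyranone allows fusion only across C4a–C8a, which places oxygen at C5 and C7 and the chain at C6.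

Step 7
Reactants: 13 2-[2,4-bis(benzyloxy)phenyl]-5,7-dihydroxy-6-(3-hydroxy-3-methylbutyl)-4H-chromen-4-one
Product: 14 2-(2,4-dihydroxyphenyl)-5,7-dihydroxy-6-(3-hydroxy-3-methylbutyl)-4H-chromen-4-one
Conditions: H2 (1 atm), 10% Pd/C, EtOAc/MeOH, rt
Reagents that add atoms: none
Why: Catalytic hydrogenolysis of aryl benzyl ethers at 1 atm and room temperature normally leaves the chromone C2=C3 bond and the tertiary alcohol untouched, and the neutral medium avoids acid-induced cyclisation of the side-chain alcohol onto the C5 or C7 hydroxyl.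

**Compound list**

1 | 2,4-bis(benzyloxy)benzaldehyde | O=Cc1ccc(OCc2ccccc2)cc1OCc1ccccc1 | starting material
2 | 2,4-bis(benzyloxy)-1-(2,2-dibromoethenyl)benzene | BrC(Br)=Cc1ccc(OCc2ccccc2)cc1OCc1ccccc1 | intermediate
3 | lithium [2,4-bis(benzyloxy)phenyl]ethynide | [Li]C#Cc1ccc(OCc2ccccc2)cc1OCc1ccccc1 | intermediate (not isolated)
4 | 3-[2,4-bis(benzyloxy)phenyl]prop-2-ynoic acid | OC(=O)C#Cc1ccc(OCc2ccccc2)cc1OCc1ccccc1 | intermediate
5 | 3-[2,4-bis(benzyloxy)phenyl]prop-2-ynoyl chloride | ClC(=O)C#Cc1ccc(OCc2ccccc2)cc1OCc1ccccc1 | intermediate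
6 | methyl acetoacetate (methyl 3-oxobutanoate) | COC(=O)CC(C)=O | starting material
7 | methyl 2-acetyl-5-[2,4-bis(benzyloxy)phenyl]-3-oxopent-4-ynoate (enolisable, drawn as the keto form) | COC(=O)C(C(C)=O)C(=O)C#Cc1ccc(OCc2ccccc2)cc1OCc1ccccc1 | intermediate (not isolated)
8 | methyl 6-[2,4-bis(benzyloxy)phenyl]-2-methyl-4-oxo-4H-pyran-3-carboxylate | COC(=O)c1c(C)oc(-c2ccc(OCc3ccccc3)cc2OCc2ccccc2)cc1=O | intermediate
9 | methyl 5-oxohexanoate | COC(=O)CCCC(C)=O | starting material
10 | methyl 5-hydroxy-5-methylhexanoate | COC(=O)CCCC(C)(C)O | intermediate (not isolated)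
11 | 6,6-dimethyltetrahydro-2H-pyran-2-one | CC1(C)CCCC(=O)O1 | intermediate
12 | methyl 6-[2,4-bis(benzyloxy)phenyl]-2-(6-hydroxy-6-methyl-2-oxoheptyl)-4-oxo-4H-pyran-3-carboxylate | COC(=O)c1c(CC(=O)CCCC(C)(C)O)oc(-c2ccc(OCc3ccccc3)cc2OCc2ccccc2)cc1=O | intermediate (not isolated)
13 | 2-[2,4-bis(benzyloxy)phenyl]-5,7-dihydroxy-6-(3-hydroxy-3-methylbutyl)-4H-chromen-4-one | CC(C)(O)CCc1c(O)cc2oc(-c3ccc(OCc4ccccc4)cc3OCc3ccccc3)cc(=O)c2c1O | intermediate
14 | 2-(2,4-dihydroxyphenyl)-5,7-dihydroxy-6-(3-hydroxy-3-methylbutyl)-4H-chromen-4-one | CC(C)(O)CCc1c(O)cc2oc(-c3ccc(O)cc3O)cc(=O)c2c1O | target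

**Step count**

Total steps: 7. Longest linear sequence: 6 (steps 1, 2, 3, 4, 6, 7); step 5 is a one-step side branch.

**Steps most likely to fail**

1. Step 6. The doubly stabilised dienolate may add too slowly to the lactone, the C7 enolate oxygen may close on the ester in place of C6, the lactone may be enolised and self-condense, or the benzylic positions of the ethers may be metallated by the excess base. The fallback uses known flavone chemistry, sets out from aldehyde 1 and comes back at target 14.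
 - Claisen–Schmidt condensation of 1 with commercial 1-[2,4-bis(benzyloxy)-6-hydroxyphenyl]ethanone (CC(=O)c1c(O)cc(OCc2ccccc2)cc1OCc1ccccc1; KOH, EtOH, rt) should give (E)-1-[2,4-bis(benzyloxy)-6-hydroxyphenyl]-3-[2,4-bis(benzyloxy)phenyl]prop-2-en-1-one F1.
 - Oxidative cyclisation (I2 cat., DMSO, 120 °C) should give 5,7-bis(benzyloxy)-2-[2,4-bis(benzyloxy)phenyl]-4H-chromen-4-one F2.
 - Chelation-controlled cleavage of the peri benzyl ether (MgBr2·OEt2, toluene, 80 °C) should give 7-(benzyloxy)-2-[2,4-bis(benzyloxy)phenyl]-5-hydroxy-4H-chromen-4-one F3.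
 - Iodination ortho to the free 5-hydroxyl (BnMe3N·ICl2, CaCO3, CH2Cl2/MeOH, rt), a known C6-selective halogenation of 5-hydroxy-7-alkoxyflavones, should give 7-(benzyloxy)-2-[2,4-bis(benzyloxy)phenyl]-5-hydroxy-6-iodo-4H-chromen-4-one F4.
 - Benzylation (BnBr, K2CO3, DMF, 60 °C) should give 5,7-bis(benzyloxy)-2-[2,4-bis(benzyloxy)phenyl]-6-iodo-4H-chromen-4-one F5.
 - Sonogashira coupling with 2-methylbut-3-yn-2-ol (PdCl2(PPh3)2, CuI, Et3N, DMF, 60 °C) should give 5,7-bis(benzyloxy)-2-[2,4-bis(benzyloxy)phenyl]-6-(3-hydroxy-3-methylbut-1-yn-1-yl)-4H-chromen-4-one F6.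
 - Hydrogenation (H2, Pd/C, EtOAc/MeOH) should saturate the alkyne and cleave the four benzyl ethers to give 14.

2. Step 4. O-acylation may compete with C-acylation, the enolate or pyridine may add in conjugate fashion to the ynoyl chloride, the triacylmethane may lose its acetyl group on work-up, or the closure may not go 6-endo. The fallback replaces the ynone cyclisation by an aldol, cyclodehydration and dehydrogenation sequence; it sets out from aldehyde 1 and comes back at pyranone 8.
 - The dianion of methyl 2-acetyl-3-oxobutanoate (CC(=O)C(C(C)=O)C(=O)OC; NaH, then n-BuLi, THF, 0 to −78 °C) should add through its terminal carbon to 1 to give rac-methyl 2-acetyl-5-[2,4-bis(benzyloxy)phenyl]-5-hydroxy-3-oxopentanoate F7.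
 - TsOH·H2O (cat.) in CH2Cl2 should close it to rac-methyl 2-[2,4-bis(benzyloxy)phenyl]-6-methyl-4-oxo-3,4-dihydro-2H-pyran-5-carboxylate F8.
 - Dehydrogenation with DDQ (dioxane, 80 °C) should give 8.

3. Step 7. The chromone C2=C3 bond may be reduced along with the benzyl ethers, or the hydrogenolysis may stall as the polyphenol adsorbs on the catalyst. The fallback exchanges the benzyl ethers for silyl ethers before ring A is built, so that no hydrogenation is needed; it sets out from pyranone 8 and comes back at target 14.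
 - Debenzylation of 8 (BCl3, pentamethylbenzene, CH2Cl2, −78 °C) should give methyl 6-(2,4-dihydroxyphenyl)-2-methyl-4-oxo-4H-pyran-3-carboxylate F9.
 - Silylation (iPr3SiCl, imidazole, DMF) should give methyl 6-{2,4-bis[(triisopropylsilyl)oxy]phenyl}-2-methyl-4-oxo-4H-pyran-3-carboxylate F10.
 - Acylation with lactone 11 and Claisen closure under the conditions of step 6 should pass through methyl 6-{2,4-bis[(triisopropylsilyl)oxy]phenyl}-2-(6-hydroxy-6-methyl-2-oxoheptyl)-4-oxo-4H-pyran-3-carboxylate F11 (not isolated) to 2-{2,4-bis[(triisopropylsilyl)oxy]phenyl}-5,7-dihydroxy-6-(3-hydroxy-3-methylbutyl)-4H-chromen-4-one F12.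
 - Desilylation (Bu4NF, AcOH, THF, 0 °C) should give 14.

**Further compounds**

F1 | step 6 | (E)-1-[2,4-bis(benzyloxy)-6-hydroxyphenyl]-3-[2,4-bis(benzyloxy)phenyl]prop-2-en-1-one | O=C(/C=C/c1ccc(OCc2ccccc2)cc1OCc1ccccc1)c1c(O)cc(OCc2ccccc2)cc1OCc1ccccc1
F2 | step 6 | 5,7-bis(benzyloxy)-2-[2,4-bis(benzyloxy)phenyl]-4H-chromen-4-one | O=c1cc(-c2ccc(OCc3ccccc3)cc2OCc2ccccc2)oc2cc(OCc3ccccc3)cc(OCc3ccccc3)c12
F3 | step 6 | 7-(benzyloxy)-2-[2,4-bis(benzyloxy)phenyl]-5-hydroxy-4H-chromen-4-one | O=c1cc(-c2ccc(OCc3ccccc3)cc2OCc2ccccc2)oc2cc(OCc3ccccc3)cc(O)c12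
F4 | step 6 | 7-(benzyloxy)-2-[2,4-bis(benzyloxy)phenyl]-5-hydroxy-6-iodo-4H-chromen-4-one | O=c1cc(-c2ccc(OCc3ccccc3)cc2OCc2ccccc2)oc2cc(OCc3ccccc3)c(I)c(O)c12
F5 | step 6 | 5,7-bis(benzyloxy)-2-[2,4-bis(benzyloxy)phenyl]-6-iodo-4H-chromen-4-one | O=c1cc(-c2ccc(OCc3ccccc3)cc2OCc2ccccc2)oc2cc(OCc3ccccc3)c(I)c(OCc3ccccc3)c12
F6 | step 6 | 5,7-bis(benzyloxy)-2-[2,4-bis(benzyloxy)phenyl]-6-(3-hydroxy-3-methylbut-1-yn-1-yl)-4H-chromen-4-one | CC(C)(O)C#Cc1c(OCc2ccccc2)cc2oc(-c3ccc(OCc4ccccc4)cc3OCc3ccccc3)cc(=O)c2c1OCc1ccccc1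
F7 | step 4 | rac-methyl 2-acetyl-5-[2,4-bis(benzyloxy)phenyl]-5-hydroxy-3-oxopentanoate | COC(=O)C(C(C)=O)C(=O)CC(O)c1ccc(OCc2ccccc2)cc1OCc1ccccc1
F8 | step 4 | rac-methyl 2-[2,4-bis(benzyloxy)phenyl]-6-methyl-4-oxo-3,4-dihydro-2H-pyran-5-carboxylate | COC(=O)C1=C(C)OC(c2ccc(OCc3ccccc3)cc2OCc2ccccc2)CC1=O
F9 | step 7 | methyl 6-(2,4-dihydroxyphenyl)-2-methyl-4-oxo-4H-pyran-3-carboxylate | COC(=O)c1c(C)oc(-c2ccc(O)cc2O)cc1=O
F10 | step 7 | methyl 6-{2,4-bis[(triisopropylsilyl)oxy]phenyl}-2-methyl-4-oxo-4H-pyran-3-carboxylate | COC(=O)c1c(C)oc(-c2ccc(O[Si](C(C)C)(C(C)C)C(C)C)cc2O[Si](C(C)C)(C(C)C)C(C)C)cc1=O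
F11 | step 7 | methyl 6-{2,4-bis[(triisopropylsilyl)oxy]phenyl}-2-(6-hydroxy-6-methyl-2-oxoheptyl)-4-oxo-4H-pyran-3-carboxylate | COC(=O)c1c(CC(=O)CCCC(C)(C)O)oc(-c2ccc(O[Si](C(C)C)(C(C)C)C(C)C)cc2O[Si](C(C)C)(C(C)C)C(C)C)cc1=O
F12 | step 7 | 2-{2,4-bis[(triisopropylsilyl)oxy]phenyl}-5,7-dihydroxy-6-(3-hydroxy-3-methylbutyl)-4H-chromen-4-one | CC(C)(O)CCc1c(O)cc2oc(-c3ccc(O[Si](C(C)C)(C(C)C)C(C)C)cc3O[Si](C(C)C)(C(C)C)C(C)C)cc(=O)c2c1O
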